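## Retrosynthetic overview

1. Target ⇐ face-selective epoxidation (two C–O bonds, the only stereocentre) of an achiral 2-arylallyl acetate that already carries all three esters. The oxirane is the only ring made and it is made last.
2. 2-Arylallyl acetate ⇐ O-acetylation of the 2-arylallyl alcohol ⇐ aryl–alkenyl C–C bond by one-pot borylation/Suzuki coupling of an aryl bromide with 2-bromoallyl alcohol.
3. Aryl bromide diester ⇐ two chemoselective O-acylations of 4-bromo-3-hydroxybenzyl alcohol: lipase isovalerylation of the benzylic OH, then mixed-anhydride angeloylation of the phenol.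
4. 4-Bromo-3-hydroxybenzyl alcohol ⇐ borane reduction of 4-bromo-3-hydroxybenzoic acid; the side chains come from isovaleric acid, angelic acid and acetic anhydride.

Assumption: the stereocentre is read as (R) (O > CH2OAc > ring CH2 > aryl); the facial sense of the new epoxidation in step 6 cannot be known in advance, so the catalyst enantiomer, with its matched amino-acid co-ligand, is chosen to deliver the (R)-epoxide.

## Route

Step 1
Reactants: 1 4-bromo-3-hydroxybenzoic acid
Product: 2 2-bromo-5-(hydroxymethyl)phenol
Conditions: BH3·THF (3 equiv), THF, 0 °C to rt; then MeOH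
Reagents that add atoms: none
Why: Borane reduction of a carboxylic acid: electrophilic BH3 reduces the acid through its acyloxyborane far faster than it touches the aryl bromide, and the phenol only consumes hydride and is freed again on methanolysis.

Step 2
Reactants: 2 2-bromo-5-(hydroxymethyl)phenol; 3 3-methylbutanoic acid (isovaleric acid)
Product: 4 (4-bromo-3-hydroxyphenyl)methyl 3-methylbutanoate
Conditions: immobilised Candida antarctica lipase B, 4 Å molecular sieves, t-BuOMe, 45 °C
Reagents that add atoms: none
Why: Lipase-catalysed esterification (acyl-enzyme transfer) acylates the primary benzylic hydroxyl only, because phenols are not acyl acceptors for this enzyme (as in lipase syntheses of vanillyl esters), and the sieves remove water to drive the equilibrium.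

Step 3
Reactants: 4 (4-bromo-3-hydroxyphenyl)methyl 3-methylbutanoate; 5 (2Z)-2-methylbut-2-enoic acid (angelic acid); 6 2,4,6-trichlorobenzoyl chloride
Product: 8 2-bromo-5-{[(3-methylbutanoyl)oxy]methyl}phenyl (2Z)-2-methylbut-2-enoate, via angelic 2,4,6-trichlorobenzoic anhydride 7 (not isolated)
Conditions: 5, 6, Et3N, toluene, 0 °C, 1 h; then 4, Et3N, rt to 40 °C
Reagents that add atoms: none
Why: Yamaguchi-type mixed-anhydride acylation: the triethylammonium phenoxide attacks the unhindered angeloyl carbonyl of 7 (the aroyl carbonyl is shielded by two ortho chlorines), and leaving out DMAP or any other nucleophilic catalyst keeps the Z alkene from isomerising to the tiglate.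

Step 4
Reactants: 8 2-bromo-5-{[(3-methylbutanoyl)oxy]methyl}phenyl (2Z)-2-methylbut-2-enoate; 9 bis(pinacolato)diboron; 10 2-bromoprop-2-en-1-ol (2-bromoallyl alcohol)
Product: 12 2-(3-hydroxyprop-1-en-2-yl)-5-{[(3-methylbutanoyl)oxy]methyl}phenyl (2Z)-2-methylbut-2-enoate, via aryl pinacol boronate 11 (not isolated)
Conditions: 9, Pd(dppf)Cl2 (3 mol%), KOAc, dioxane, 85 °C; then 10 (1.5 equiv), K3PO4, H2O (5 equiv), 55 °C
Reagents that add atoms: none
Why: One-pot Miyaura borylation then Suzuki–Miyaura coupling: acetate-mediated borylation tolerates the esters, boronate 11 then transmetalates to the alkenylpalladium formed from the vinyl C–Br bond of 10, and using the free allylic alcohol instead of an allylic acetate gives zerovalent palladium no leaving group to ionise, while phosphate with little water spares the aryl ester.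

Step 5
Reactants: 12 2-(3-hydroxyprop-1-en-2-yl)-5-{[(3-methylbutanoyl)oxy]methyl}phenyl (2Z)-2-methylbut-2-enoate
Product: 13 2-[3-(acetyloxy)prop-1-en-2-yl]-5-{[(3-methylbutanoyl)oxy]methyl}phenyl (2Z)-2-methylbut-2-enoate
Conditions: Ac2O, pyridine, CH2Cl2, 0 °C to rt
Reagents that add atoms: acetic anhydride CC(=O)OC(C)=O
Why: Plain O-acetylation (nucleophilic acyl substitution) of the only free hydroxyl, run without DMAP so that the angelate geometry and the aryl ester are left alone.

Step 6
Reactants: 13 2-[3-(acetyloxy)prop-1-en-2-yl]-5-{[(3-methylbutanoyl)oxy]methyl}phenyl (2Z)-2-methylbut-2-enoate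
Product: 14 2-[(2R)-2-(acetoxymethyl)oxiran-2-yl]-5-{[(3-methylbutanoyl)oxy]methyl}phenyl (2Z)-2-methylbut-2-enoate
Conditions: [Fe(Me2N-PDP)(OTf)2] (2 mol%, the enantiomer that delivers 14; Me2N-PDP = C2-symmetric 1,1'-bis{[4-(dimethylamino)pyridin-2-yl]methyl}-2,2'-bipyrrolidine), N-naphthalimido-isoleucine (4 mol%, enantiomer matched to the catalyst), 30% aq. H2O2 (1.8 equiv, slow addition), MeCN, −30 °C
Reagents that add atoms: hydrogen peroxide OO
Why: Proposed new method: enantioselective epoxidation of a 2-arylallyl acetate by a non-heme divalent iron complex and H2O2, in which the amino-acid co-ligand binds cis to the iron hydroperoxide, its carboxylic acid protonates the distal oxygen and drives O–O heterolysis to an electrophilic pentavalent oxo-iron carboxylate that attacks the unhindered CH2 terminus of the 1,1-disubstituted alkene first, while the pocket made by the bipyrrolidine backbone and the bulky carboxylate distinguishes the ortho-twisted aryl group from the CH2OAc arm and so delivers oxygen to the face that makes the quaternary centre (R); the electron-poor angelate C=C should react much more slowly with this electrophilic oxidant and the cold, near-neutral medium leaves the esters and the new epoxide intact; the closest known reaction type is the iron/amino-acid co-ligand epoxidation of α-alkylstyrenes with H2O2, which has not been shown for allylic esters or ortho-acyloxy aryl groups.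

## Compound list

1 | 4-bromo-3-hydroxybenzoic acid | OC(=O)c1ccc(Br)c(O)c1 | starting material
2 | 2-bromo-5-(hydroxymethyl)phenol (4-bromo-3-hydroxybenzyl alcohol) | OCc1ccc(Br)c(O)c1 | intermediate
3 | 3-methylbutanoic acid (isovaleric acid) | CC(C)CC(=O)O | starting material
4 | (4-bromo-3-hydroxyphenyl)methyl 3-methylbutanoate | CC(C)CC(=O)OCc1ccc(Br)c(O)c1 | intermediate
5 | (2Z)-2-methylbut-2-enoic acid (angelic acid) | C/C=C(/C)C(=O)O | starting material
6 | 2,4,6-trichlorobenzoyl chloride | O=C(Cl)c1c(Cl)cc(Cl)cc1Cl | starting material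
7 | (2Z)-2-methylbut-2-enoic 2,4,6-trichlorobenzoic anhydride | C/C=C(/C)C(=O)OC(=O)c1c(Cl)cc(Cl)cc1Cl | intermediate
8 | 2-bromo-5-{[(3-methylbutanoyl)oxy]methyl}phenyl (2Z)-2-methylbut-2-enoate | C/C=C(/C)C(=O)Oc1cc(COC(=O)CC(C)C)ccc1Br | intermediate
9 | bis(pinacolato)diboron | CC1(C)OB(OC1(C)C)B1OC(C)(C)C(C)(C)O1 | starting material
10 | 2-bromoprop-2-en-1-ol (2-bromoallyl alcohol) | OCC(Br)=C | starting material
11 | 5-{[(3-methylbutanoyl)oxy]methyl}-2-(4,4,5,5-tetramethyl-1,3,2-dioxaborolan-2-yl)phenyl (2Z)-2-methylbut-2-enoate | C/C=C(/C)C(=O)Oc1cc(COC(=O)CC(C)C)ccc1B1OC(C)(C)C(C)(C)O1 | intermediate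
12 | 2-(3-hydroxyprop-1-en-2-yl)-5-{[(3-methylbutanoyl)oxy]methyl}phenyl (2Z)-2-methylbut-2-enoate | C/C=C(/C)C(=O)Oc1cc(COC(=O)CC(C)C)ccc1C(=C)CO | intermediate
13 | 2-[3-(acetyloxy)prop-1-en-2-yl]-5-{[(3-methylbutanoyl)oxy]methyl}phenyl (2Z)-2-methylbut-2-enoate | C/C=C(/C)C(=O)Oc1cc(COC(=O)CC(C)C)ccc1C(=C)COC(C)=O | intermediate
14 | 2-[(2R)-2-(acetoxymethyl)oxiran-2-yl]-5-{[(3-methylbutanoyl)oxy]methyl}phenyl (2Z)-2-methylbut-2-enoate | C/C=C(/C)C(=O)Oc1cc(COC(=O)CC(C)C)ccc1[C@]1(COC(C)=O)CO1 | target

## Step count and risk

Total steps: 6. Longest linear sequence: 6 (steps 1 to 6).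

**Step 6 (the proposed new epoxidation)** is the most likely to fail. The allylic acetate and the twisted aryl group lower the nucleophilicity of the alkene, the enantiomeric excess may be modest, and the angelate double bond may compete for oxidant. The enantiomeric excess is read by chiral HPLC and the sense is checked against material from the fallback.

The fallback is known chemistry. It sets out from 12 and comes back at 14. Sharpless asymmetric epoxidation of the free allylic alcohol (Ti(OiPr)4 10 mol%, L-(+)-diethyl tartrate 12 mol%, tert-butyl hydroperoxide, 4 Å sieves, CH2Cl2, −20 °C) gives the epoxy alcohol 2-[(2S)-2-(hydroxymethyl)oxiran-2-yl]-5-{[(3-methylbutanoyl)oxy]methyl}phenyl (2Z)-2-methylbut-2-enoate F1. This reaction has precedent for 2-arylallyl alcohols with ortho-substituted aryl groups. L-(+)-tartrate gives the (S)-epoxy alcohol, the same sense it gives (S)-glycidol from allyl alcohol. Acetylation (Ac2O, pyridine, 0 °C) turns F1 into 14; the descriptor changes from S to R only because the priorities change, no bond at the stereocentre is touched.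

**Step 4 (borylation/Suzuki coupling)** is the second risk. The aryl angelate may hydrolyse under aqueous base or migrate to the new neighbouring primary alcohol, and the ortho-substituted boronate may protodeboronate.

The fallback sets out from 8 and comes back at 13, bypassing 12. Anhydrous Suzuki coupling of 8 with isopropenylboronic acid pinacol ester (Pd(dppf)Cl2, CsF, dioxane, 80 °C) gives the isopropenylarene 5-{[(3-methylbutanoyl)oxy]methyl}-2-(prop-1-en-2-yl)phenyl (2Z)-2-methylbut-2-enoate F2, with no free alcohol and no water. Ionic allylic bromination (N-bromosuccinimide, cat. TsOH, THF, reflux), the standard route from α-methylstyrenes to 2-arylallyl bromides, gives the allylic bromide 2-(3-bromoprop-1-en-2-yl)-5-{[(3-methylbutanoyl)oxy]methyl}phenyl (2Z)-2-methylbut-2-enoate F3. Displacement with KOAc in DMF at rt gives 13.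

**Step 3 (angeloylation)** is the third risk. Angelic acid derivatives isomerise easily to the tiglate (E) series, and the two aryl esters would be hard to separate; the geometry is checked by 1H NMR of the vinyl proton.

The fallback sets out from 4 and comes back at 8, and builds the Z alkene instead of transferring it. Esterification of 4 with 2-[bis(2,2,2-trifluoroethoxy)phosphoryl]propanoic acid (a known reagent; N,N'-dicyclohexylcarbodiimide, cat. DMAP, CH2Cl2) gives the aryl phosphonopropanoate 2-bromo-5-{[(3-methylbutanoyl)oxy]methyl}phenyl 2-[bis(2,2,2-trifluoroethoxy)phosphoryl]propanoate F4. Still–Gennari olefination with acetaldehyde (KN(SiMe3)2, 18-crown-6, THF, −78 °C) then gives the Z-trisubstituted enoate 8.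

## Further compounds

F1 | step 6 | 2-[(2S)-2-(hydroxymethyl)oxiran-2-yl]-5-{[(3-methylbutanoyl)oxy]methyl}phenyl (2Z)-2-methylbut-2-enoate | C/C=C(/C)C(=O)Oc1cc(COC(=O)CC(C)C)ccc1[C@]1(CO)CO1
F2 | step 4 | 5-{[(3-methylbutanoyl)oxy]methyl}-2-(prop-1-en-2-yl)phenyl (2Z)-2-methylbut-2-enoate | C/C=C(/C)C(=O)Oc1cc(COC(=O)CC(C)C)ccc1C(C)=C
F3 | step 4 | 2-(3-bromoprop-1-en-2-yl)-5-{[(3-methylbutanoyl)oxy]methyl}phenyl (2Z)-2-methylbut-2-enoate | C/C=C(/C)C(=O)Oc1cc(COC(=O)CC(C)C)ccc1C(=C)CBr
F4 | step 3 | 2-bromo-5-{[(3-methylbutanoyl)oxy]methyl}phenyl 2-[bis(2,2,2-trifluoroethoxy)phosphoryl]propanoate | CC(C(=O)Oc1cc(COC(=O)CC(C)C)ccc1Br)P(=O)(OCC(F)(F)F)OCC(F)(F)F
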